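**Retrosynthetic overview**
1. Halimane locants are used throughout: ring A = C1–C5/C10, ring B = C5–C10, side chain C11–C15 (C15 = CO2H, C16 on C13), C17 on C8, C18 = CH2OAc and C19 on C4, C20 on C9. The C7 ketone comes from Rh-catalysed allylic C–H oxidation of a Δ5-alkene, and the acid from a tert-butyl ester.
2. The C4 quaternary centre and the Δ5 bond come from deconjugative hydroxymethylation of a ring A Δ4-3-ketone; the C3 oxygen is then removed by tosylhydrazone reduction.
3. Ring A is annulated (Robinson type: C10–C1, then C4=C5) onto a regiodefined ring B enolate with an α-silyl vinyl ketone (fragment 3), in the same flask in which that enolate is made.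
4. The enolate comes from the key convergent step: copper-catalysed conjugate coupling of a side-chain B-alkyl-9-BBN (from fragment 2) with (S)-3,4-dimethylcyclohex-2-enone (fragment 1), which forms C9–C11 and the C9 quaternary centre trans to the C8 methyl.
5. Ring order: ring B first (organocatalytic Michael addition, then aldol condensation in step 2), ring A second (step 11).

Assumption: the target is the (4R,8R,9S,10S,13R) isomer encoded by the SMILES, and the Evans oxazolidinone is a recoverable chiral auxiliary (a reagent, returned in step 7).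

**Fragment 1: ring B enone**

Step 1
Reactants: 1 propanal; 2 but-3-en-2-one
Product: 3 (S)-2-methyl-5-oxohexanal
Conditions: (R)-2-[diphenyl(trimethylsilyloxy)methyl]pyrrolidine (5 mol%), ethyl 3,4-dihydroxybenzoate (20 mol%), neat, 4 °C
Reagents that add atoms: none
Why: Enamine-mediated organocatalytic Michael addition; the (R)-diarylprolinol ether forms the (E)-enamine of propanal and blocks one face, so the enone adds to give the (S)-α-methyl aldehyde (the mirror-image catalyst gives the (R)-series), which sets C8.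

Step 2
Reactants: 3 (S)-2-methyl-5-oxohexanal
Product: 4 (S)-4-methylcyclohex-2-en-1-one
Conditions: LiOH (0.1 equiv), i-PrOH, 0 → 25 °C
Reagents that add atoms: none
Why: Intramolecular aldol condensation of the methyl ketone onto the aldehyde closes ring B; under mild base, ring closure and dehydration outrun α-epimerisation, and the stereocentre becomes the γ-carbon of the enone.

Step 3
Reactants: 4 (S)-4-methylcyclohex-2-en-1-one
Product: 5 trimethyl{[(3R,4S)-3,4-dimethylcyclohex-1-en-1-yl]oxy}silane
Conditions: MeMgBr, CuBr·SMe2 (5 mol%), TMSCl, DMPU, THF, −78 °C; Et3N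
Reagents that add atoms: methylmagnesium bromide C[Mg]Br; chlorotrimethylsilane C[Si](C)(C)Cl
Why: Copper-catalysed, TMSCl-accelerated conjugate addition (Kuwajima–Nakamura conditions) gives the regiodefined silyl enol ether; methyl adds trans to the C4 methyl, but this new centre is erased in step 4.

Step 4
Reactants: 5 trimethyl{[(3R,4S)-3,4-dimethylcyclohex-1-en-1-yl]oxy}silane
Product: 6 (S)-3,4-dimethylcyclohex-2-en-1-one
Conditions: Pd(OAc)2 (10 mol%), O2 (1 atm), DMSO, 25 °C
Reagents that add atoms: none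
Why: Saegusa–Ito oxidation (aerobic variant); divalent palladium forms the C-bound enolate and β-hydride elimination gives the 3-methyl enone without touching the C8 stereocentre.

**Fragment 2: side-chain alkene**

Step 5
Reactants: 7 (E)-but-2-enoyl chloride
Product: 8 4-benzyl-3-[(E)-but-2-enoyl]-1,3-oxazolidin-2-one
Conditions: 4-benzyl-1,3-oxazolidin-2-one (the enantiomer that gives the (S)-3-methylpent-4-enoyl adduct in step 6), n-BuLi, THF, −78 °C; then 7
Reagents that add atoms: 4-benzyl-1,3-oxazolidin-2-one O=C1NC(Cc2ccccc2)CO1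
Why: N-acylation of the lithiated Evans oxazolidinone by the acid chloride.

Step 6
Reactants: 8 4-benzyl-3-[(E)-but-2-enoyl]-1,3-oxazolidin-2-one
Product: 9 4-benzyl-3-[(S)-3-methylpent-4-enoyl]-1,3-oxazolidin-2-one
Conditions: CH2=CHMgBr, CuBr·SMe2 (0.3 equiv), THF–SMe2, −78 → −20 °C; aq. NH4Cl
Reagents that add atoms: vinylmagnesium bromide C=C[Mg]Br
Why: Auxiliary-controlled copper-mediated conjugate addition; the magnesium-chelated s-cis N-enoyl imide is attacked on the face opposite the benzyl group, setting the future C13 centre ((S) here, (R) once the vinyl group is saturated).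

Step 7
Reactants: 9 4-benzyl-3-[(S)-3-methylpent-4-enoyl]-1,3-oxazolidin-2-one
Product: 10 (S)-3-methylpent-4-enoic acid
Conditions: LiOH, H2O2, THF–H2O, 0 °C; Na2SO3; HCl
Reagents that add atoms: hydrogen peroxide (as LiOOH) OO
Why: Hydroperoxide hydrolysis cleaves the exocyclic imide carbonyl selectively and returns the auxiliary without touching the β-stereocentre.

Step 8
Reactants: 10 (S)-3-methylpent-4-enoic acid
Product: 11 tert-butyl (S)-3-methylpent-4-enoate
Conditions: 2-methylpropene, H2SO4 (cat.), CH2Cl2, 25 °C, sealed vessel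
Reagents that add atoms: 2-methylpropene CC(C)=C
Why: Acid-catalysed esterification by tert-butyl cation capture gives a base-stable, acid-labile ester; the monosubstituted alkene is far less easily protonated than 2-methylpropene.

**Fragment 3: annulation reagent**

Step 9
Reactants: 12 (1-bromoethenyl)trimethylsilane; 1 propanal
Product: 14 2-(trimethylsilyl)pent-1-en-3-ol, via Grignard reagent 13 (not isolated)
Conditions: Mg, THF, reflux; then 1, 0 °C; aq. NH4Cl
Reagents that add atoms: none
Why: Grignard formation from the α-bromovinylsilane and 1,2-addition to the aldehyde; the racemic carbinol centre is removed in step 10.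

Step 10
Reactants: 14 2-(trimethylsilyl)pent-1-en-3-ol
Product: 15 2-(trimethylsilyl)pent-1-en-3-one
Conditions: CrO3, H2SO4, acetone, 0 °C
Reagents that add atoms: none
Why: Jones oxidation of the allylic alcohol gives the α-silyl vinyl ketone, a Stork–Ganem-type annulation reagent that resists polymerisation under aprotic enolate conditions.

**Union and completion**

Step 11
Reactants: 11 tert-butyl (S)-3-methylpent-4-enoate; 6 (S)-3,4-dimethylcyclohex-2-en-1-one; 15 2-(trimethylsilyl)pent-1-en-3-one
Product: 19 tert-butyl (3R)-3-methyl-5-[(1R,2S,8aS)-1,2,5-trimethyl-6-oxo-1,2,3,4,6,7,8,8a-octahydronaphthalen-1-yl]pentanoate, via B-alkyl-9-BBN 16 (not isolated), via potassium enolate 17 (not isolated), via Michael adduct 18 (not isolated)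
Conditions: (9-BBN-H)2, THF, 60 °C; KOMe (1.2 equiv); 6, CuCl (10 mol%), 1,3-dimesitylimidazolinium chloride (12 mol%), toluene–THF, 40 °C; 15 (1.5 equiv), −78 → −20 °C; NaOMe (2 equiv), MeOH, 25 → 60 °C; aq. NH4Cl
Reagents that add atoms: none
Why: Proposed new method: copper/N-heterocyclic-carbene-catalysed conjugate coupling of an ester-bearing B-alkyl-9-BBN with a β,β-disubstituted, γ-branched cyclohexenone, telescoped into annulation of the enolate it releases; anti-Markovnikov hydroboration gives 16, whose methoxyborate transmetalates to a carbene-ligated monovalent copper alkyl, which adds to 6 through a trivalent copper β-cuprio enolate anti to the pseudoaxial C8 methyl, so reductive elimination forms C9–C11 trans to C8–Me (C8 and C9 methyls cis) and the copper enolate is turned over by further borate to the regiodefined potassium enolate 17, held as a weakly basic ate complex with B-methoxy-9-BBN that resists proton exchange; 17 then adds at C10 to the α-silyl vinyl ketone (Stork–Ganem/Boeckman-type conjugate addition–annulation), methoxide removes silicon from 18 and closes ring A by aldol condensation, and C10 (γ to the new enone) equilibrates to the isomer with H-10 anti to the axial C9 methyl and C1 equatorial on ring B; the closest known reactions are copper-catalysed conjugate additions of alkyl-9-BBN reagents to chelating acyl-imidazole enones, copper-catalysed additions of alkylzirconocenes or Grignard reagents to 3-methylcyclohexenones, and stoichiometric cuprate addition–annulation with α-silyl vinyl ketones.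

Step 12
Reactants: 19 tert-butyl (3R)-3-methyl-5-[(1R,2S,8aS)-1,2,5-trimethyl-6-oxo-1,2,3,4,6,7,8,8a-octahydronaphthalen-1-yl]pentanoate
Product: 21 tert-butyl (3R)-5-[(1R,2S,5R,8aS)-5-(hydroxymethyl)-1,2,5-trimethyl-6-oxo-1,2,3,5,6,7,8,8a-octahydronaphthalen-1-yl]-3-methylpentanoate, via potassium dienolate 20 (not isolated)
Conditions: KOt-Bu, t-BuOH–THF, 25 °C; CH2O (g), −78 °C; aq. NH4Cl, −78 °C
Reagents that add atoms: formaldehyde C=O
Why: Deconjugative α-hydroxymethylation (aldol reaction of the thermodynamic extended dienolate); formaldehyde attacks C4 axially from the α face (the face of axial H-10, leading directly to the ring A chair), placing CH2OH cis to H-10 and moving the alkene to C5=C6, while the cold quench prevents retro-aldol loss.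

Step 13
Reactants: 21 tert-butyl (3R)-5-[(1R,2S,5R,8aS)-5-(hydroxymethyl)-1,2,5-trimethyl-6-oxo-1,2,3,5,6,7,8,8a-octahydronaphthalen-1-yl]-3-methylpentanoate
Product: 22 tert-butyl (3R)-5-[(1R,2S,5R,8aS)-5-(acetoxymethyl)-1,2,5-trimethyl-6-oxo-1,2,3,5,6,7,8,8a-octahydronaphthalen-1-yl]-3-methylpentanoate
Conditions: Ac2O, pyridine, DMAP (cat.), CH2Cl2, 0 → 25 °C
Reagents that add atoms: acetic anhydride CC(=O)OC(C)=O
Why: Nucleophile-catalysed acetylation of the neopentyl primary alcohol installs the final acetate and blocks retro-aldol; C4 has no hydrogen, so the β-acetoxy ketone cannot eliminate.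

Step 14
Reactants: 22 tert-butyl (3R)-5-[(1R,2S,5R,8aS)-5-(acetoxymethyl)-1,2,5-trimethyl-6-oxo-1,2,3,5,6,7,8,8a-octahydronaphthalen-1-yl]-3-methylpentanoate
Product: 24 tert-butyl (3R)-5-[(1R,2S,5R,8aS)-5-(acetoxymethyl)-1,2,5-trimethyl-1,2,3,5,6,7,8,8a-octahydronaphthalen-1-yl]-3-methylpentanoate, via tosylhydrazone 23 (not isolated)
Conditions: TsNHNH2, PPTS (cat.), THF, 60 °C; then catecholborane, CHCl3, 0 °C; NaOAc·3H2O, reflux
Reagents that add atoms: none
Why: Caglioti-type ketone deoxygenation in the Kabalka variant; catecholborane reduces the tosylhydrazone, and acetate-triggered loss of sulfinate and N2 leaves CH2 at C3 under conditions that spare both esters and the non-conjugated alkene.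

Step 15
Reactants: 24 tert-butyl (3R)-5-[(1R,2S,5R,8aS)-5-(acetoxymethyl)-1,2,5-trimethyl-1,2,3,5,6,7,8,8a-octahydronaphthalen-1-yl]-3-methylpentanoate
Product: 25 tert-butyl (3R)-5-[(1S,2R,5R,8aS)-5-(acetoxymethyl)-1,2,5-trimethyl-3-oxo-1,2,3,5,6,7,8,8a-octahydronaphthalen-1-yl]-3-methylpentanoate
Conditions: Rh2(cap)4 (cap = caprolactamate, 1 mol%), t-BuOOH (70% aq.), ClCH2CH2Cl, 40 °C
Reagents that add atoms: tert-butyl hydroperoxide CC(C)(C)OO
Why: Dirhodium-catalysed allylic C–H oxidation (the method used for Δ5-steroid to 7-ketone conversion); tert-butylperoxyl radicals abstract hydrogen at C7, the only allylic methylene, because C4 has no hydrogen and the tertiary H-10 is shielded by the syn-axial CH2OAc and the C9 quaternary centre.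

Step 16
Reactants: 25 tert-butyl (3R)-5-[(1S,2R,5R,8aS)-5-(acetoxymethyl)-1,2,5-trimethyl-3-oxo-1,2,3,5,6,7,8,8a-octahydronaphthalen-1-yl]-3-methylpentanoate
Product: 26 (3R)-5-[(1S,2R,5R,8aS)-5-(acetoxymethyl)-1,2,5-trimethyl-3-oxo-1,2,3,5,6,7,8,8a-octahydronaphthalen-1-yl]-3-methylpentanoic acid
Conditions: CF3CO2H, CH2Cl2, 0 → 25 °C
Reagents that add atoms: none
Why: Acidolysis of the tert-butyl ester (loss of 2-methylpropene) frees the acid while the primary acetate and the enone survive; the short, cold exposure limits enolisation at C8.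

**Compound list**
1 | propanal | CCC=O | starting material
2 | but-3-en-2-one | CC(=O)C=C | starting material
3 | (S)-2-methyl-5-oxohexanal | CC(=O)CC[C@H](C)C=O | intermediate
4 | (S)-4-methylcyclohex-2-en-1-one | O=C1CC[C@H](C)C=C1 | intermediate
5 | trimethyl{[(3R,4S)-3,4-dimethylcyclohex-1-en-1-yl]oxy}silane | C[Si](C)(C)OC1=C[C@H](C)[C@@H](C)CC1 | intermediate
6 | (S)-3,4-dimethylcyclohex-2-en-1-one | O=C1CC[C@H](C)C(C)=C1 | intermediate
7 | (E)-but-2-enoyl chloride | C/C=C/C(Cl)=O | starting material
8 | 4-benzyl-3-[(E)-but-2-enoyl]-1,3-oxazolidin-2-one (one enantiomer; auxiliary drawn without its configuration here, in 9 and in step 5) | C/C=C/C(=O)N1C(Cc2ccccc2)COC1=O | intermediate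
9 | 4-benzyl-3-[(S)-3-methylpent-4-enoyl]-1,3-oxazolidin-2-one | C=C[C@@H](C)CC(=O)N1C(Cc2ccccc2)COC1=O | intermediate
10 | (S)-3-methylpent-4-enoic acid | C=C[C@@H](C)CC(=O)O | intermediate
11 | tert-butyl (S)-3-methylpent-4-enoate | C=C[C@@H](C)CC(=O)OC(C)(C)C | intermediate
12 | (1-bromoethenyl)trimethylsilane | C=C(Br)[Si](C)(C)C | starting material
13 | [1-(trimethylsilyl)ethenyl]magnesium bromide | C=C([Mg]Br)[Si](C)(C)C | intermediate
14 | 2-(trimethylsilyl)pent-1-en-3-ol (racemic) | CCC(O)C(=C)[Si](C)(C)C | intermediate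
15 | 2-(trimethylsilyl)pent-1-en-3-one | CCC(=O)C(=C)[Si](C)(C)C | intermediate
16 | tert-butyl (R)-5-(9-borabicyclo[3.3.1]nonan-9-yl)-3-methylpentanoate | CC(C)(C)OC(=O)C[C@H](C)CCB1C2CCCC1CCC2 | intermediate
17 | potassium (3R,4S)-3-[(3R)-5-tert-butoxy-3-methyl-5-oxopentyl]-3,4-dimethylcyclohex-1-en-1-olate | [K+].[O-]C1=C[C@](C)(CC[C@@H](C)CC(=O)OC(C)(C)C)[C@@H](C)CC1 | intermediate
18 | tert-butyl (3R)-5-{(1R,6S)-1,6-dimethyl-3-oxo-2-[3-oxo-2-(trimethylsilyl)pentyl]cyclohexyl}-3-methylpentanoate (epimers at the two new CH centres) | CCC(=O)C([Si](C)(C)C)CC1C(=O)CC[C@H](C)[C@@]1(C)CC[C@@H](C)CC(=O)OC(C)(C)C | intermediate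
19 | tert-butyl (3R)-3-methyl-5-[(1R,2S,8aS)-1,2,5-trimethyl-6-oxo-1,2,3,4,6,7,8,8a-octahydronaphthalen-1-yl]pentanoate | CC1=C2CC[C@H](C)[C@@](C)(CC[C@@H](C)CC(=O)OC(C)(C)C)[C@@H]2CCC1=O | intermediate
20 | potassium (4aS,5R,6S)-5-[(3R)-5-tert-butoxy-3-methyl-5-oxopentyl]-1,5,6-trimethyl-3,4,4a,5,6,7-hexahydronaphthalen-2-olate | [K+].CC1=C([O-])CC[C@@H]2C1=CC[C@H](C)[C@@]2(C)CC[C@@H](C)CC(=O)OC(C)(C)C | intermediate
21 | tert-butyl (3R)-5-[(1R,2S,5R,8aS)-5-(hydroxymethyl)-1,2,5-trimethyl-6-oxo-1,2,3,5,6,7,8,8a-octahydronaphthalen-1-yl]-3-methylpentanoate | OC[C@]1(C)C(=O)CC[C@@H]2C1=CC[C@H](C)[C@@]2(C)CC[C@@H](C)CC(=O)OC(C)(C)C | intermediate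
22 | tert-butyl (3R)-5-[(1R,2S,5R,8aS)-5-(acetoxymethyl)-1,2,5-trimethyl-6-oxo-1,2,3,5,6,7,8,8a-octahydronaphthalen-1-yl]-3-methylpentanoate | CC(=O)OC[C@]1(C)C(=O)CC[C@@H]2C1=CC[C@H](C)[C@@]2(C)CC[C@@H](C)CC(=O)OC(C)(C)C | intermediate
23 | tert-butyl (3R)-5-[(1R,2S,5S,8aS)-5-(acetoxymethyl)-1,2,5-trimethyl-6-(tosylhydrazinylidene)-1,2,3,5,6,7,8,8a-octahydronaphthalen-1-yl]-3-methylpentanoate | CC(=O)OC[C@]1(C)C(=NNS(=O)(=O)c3ccc(C)cc3)CC[C@@H]2C1=CC[C@H](C)[C@@]2(C)CC[C@@H](C)CC(=O)OC(C)(C)C | intermediate
24 | tert-butyl (3R)-5-[(1R,2S,5R,8aS)-5-(acetoxymethyl)-1,2,5-trimethyl-1,2,3,5,6,7,8,8a-octahydronaphthalen-1-yl]-3-methylpentanoate | CC(=O)OC[C@]1(C)CCC[C@@H]2C1=CC[C@H](C)[C@@]2(C)CC[C@@H](C)CC(=O)OC(C)(C)C | intermediate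
25 | tert-butyl (3R)-5-[(1S,2R,5R,8aS)-5-(acetoxymethyl)-1,2,5-trimethyl-3-oxo-1,2,3,5,6,7,8,8a-octahydronaphthalen-1-yl]-3-methylpentanoate | CC(=O)OC[C@]1(C)CCC[C@@H]2C1=CC(=O)[C@H](C)[C@@]2(C)CC[C@@H](C)CC(=O)OC(C)(C)C | intermediate
26 | (3R)-5-[(1S,2R,5R,8aS)-5-(acetoxymethyl)-1,2,5-trimethyl-3-oxo-1,2,3,5,6,7,8,8a-octahydronaphthalen-1-yl]-3-methylpentanoic acid (CNP0210381.1) | CC(=O)OC[C@]1(C)CCC[C@@H]2C1=CC(=O)[C@H](C)[C@@]2(C)CC[C@@H](C)CC(=O)O | target

**Step count**
Total: 16 steps. Longest linear sequence: 10 steps (steps 1–4 then 11–16, or equally steps 5–8 then 11–16).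

**Three steps most likely to fail**

Step 11 (the proposed new coupling–annulation). The borate-to-copper transfer may be too slow for a β,β-disubstituted enone. The basic medium may erode the γ-stereocentre of 6. The boron-complexed enolate may be too unreactive toward 15, or residual alkylcopper may add to 15. The fallback uses known chemistry, sets out from 11 and 6, and comes back to the route at 17. Hydrozirconation of 11 with Cp2Zr(H)Cl (CH2Cl2, 25 °C; tert-butyl esters tolerate short exposure) gives the alkylzirconocene chloride F1. F1 is added to 6 under established conditions for quaternary centres on 3-methylcyclohexenones: CuCl (10 mol%), a phosphoramidite ligand matched to the substrate bias, AgOTf (11 mol%), TMSCl, t-BuOMe, 25 °C. The TMSCl present traps the enolate, and anhydrous work-up (Et3N, pentane) gives the trimethylsilyl enol ether F2, which can be purified. KOt-Bu (THF, −40 °C) then cleaves F2 to potassium enolate 17, now free of boron and copper residues. From 17 the route continues as in step 11 (15 at −78 °C, then NaOMe/MeOH) through 18 to 19.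

Step 12 (deconjugative hydroxymethylation). Risks are retro-aldol loss, a second hydroxymethylation at C2, attack at C6 or on oxygen, and imperfect face selectivity with so small an electrophile. The fallback sets out from 19 and returns at 21, replacing the reversible aldol by an irreversible SN2 alkylation. The same potassium dienolate (KOt-Bu, t-BuOH–THF) is alkylated with 4-methoxybenzyl chloromethyl ether and NaI to give the 4-methoxybenzyl ether F3, again by axial α-attack at C4. DDQ in CH2Cl2–pH 7 buffer then removes the benzyl group to give 21.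

Step 15 (allylic C–H oxidation). Risks are hydrogen abstraction at the tertiary allylic C10–H (transposed or peroxidic by-products) and incomplete conversion at the hindered alkene. The fallback sets out from 24 and returns at 25 by an epoxide route that never forms an allylic radical. mCPBA (CH2Cl2, NaHCO3, 0 °C) gives the 5,6-epoxide F4 (either face serves). PhSeSePh/NaBH4 (EtOH) opens it at C6 to the hydroxy selenide F5. H2O2 (THF, 0 → 25 °C) then brings about selenoxide syn-elimination toward C7, giving the tertiary allylic alcohol F6. Pyridinium chlorochromate, C5H5NH[CrO3Cl] (CH2Cl2, 25 °C), effects the oxidative 1,3-transposition (Babler–Dauben) to the enone 25. If the acetate is partly cleaved in the selenide step, it is restored with Ac2O/pyridine before the oxidation.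

**Further compounds**
F1 | step 11 | chlorobis(cyclopentadienyl)[(3S)-5-tert-butoxy-3-methyl-5-oxopentyl]zirconium | Cl[Zr](CC[C@@H](C)CC(=O)OC(C)(C)C)(C1C=CC=C1)C1C=CC=C1
F2 | step 11 | tert-butyl (3R)-5-[(1R,6S)-1,6-dimethyl-3-(trimethylsilyloxy)cyclohex-2-en-1-yl]-3-methylpentanoate | C[Si](C)(C)OC1=C[C@](C)(CC[C@@H](C)CC(=O)OC(C)(C)C)[C@@H](C)CC1
F3 | step 12 | tert-butyl (3R)-5-[(1R,2S,5R,8aS)-5-[(4-methoxybenzyloxy)methyl]-1,2,5-trimethyl-6-oxo-1,2,3,5,6,7,8,8a-octahydronaphthalen-1-yl]-3-methylpentanoate | COc1ccc(COC[C@]2(C)C(=O)CC[C@@H]3C2=CC[C@H](C)[C@@]3(C)CC[C@@H](C)CC(=O)OC(C)(C)C)cc1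
F4 | step 15 | 5,6-epoxide of 24 (halimane numbering; epoxide face not defined) | CC(=O)OC[C@]1(C)CCC[C@@H]2C13OC3C[C@H](C)[C@@]2(C)CC[C@@H](C)CC(=O)OC(C)(C)C
F5 | step 15 | 5-hydroxy-6-(phenylselanyl) derivative of 24 (halimane numbering) | CC(=O)OC[C@]1(C)CCC[C@@H]2C1(O)C([Se]c3ccccc3)C[C@H](C)[C@@]2(C)CC[C@@H](C)CC(=O)OC(C)(C)C
F6 | step 15 | tert-butyl (3R)-5-[5-(acetoxymethyl)-4a-hydroxy-1,2,5-trimethyl-1,2,4a,5,6,7,8,8a-octahydronaphthalen-1-yl]-3-methylpentanoate | CC(=O)OC[C@]1(C)CCC[C@@H]2C1(O)C=C[C@H](C)[C@@]2(C)CC[C@@H](C)CC(=O)OC(C)(C)C
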